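**Retrosynthetic overview**
1. 21 ⇒ 19: open the N–CH(OH) carbinolamine. Ring D closes last, and the OH settles under thermodynamic control.
2. 19/18 ⇒ 15 + CO2: cut C4a–O and N–C(=O) of the bridged carbamate (oxidative dearomative carboxylative cyclisation).
3. 15 ⇒ 13 + CH2O (Henry reaction sets the quaternary C–N centre). 13 ⇒ 10 + PhNHNH2 (Fischer synthesis, rings A/B).
4. 10 ⇒ 7 + 8: an organocatalytic double Michael ([4+2]) reaction builds ring C, including the CMe2 carbon.
5. 7 ⇒ 4 ⇒ 3 ⇒ 1 + 2: an organocatalytic intramolecular aza-Michael reaction makes ring E and the first stereocentre. Ring order: E → C → A/B → carbamate bridge → D.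

Assumption: the carbinolamine carbon is configurationally labile (iminium/OH exchange), so it is set thermodynamically in the last step; 1 and 8 are taken as catalogue chemicals.

**Step 1**
Reactants: 1 tert-butyl pent-4-en-1-ylcarbamate; 2 (E)-but-2-enal
Product: 3 tert-butyl [(E)-6-oxohex-4-en-1-yl]carbamate
Conditions: Hoveyda–Grubbs II (3 mol %), 2 (5 equiv), CH2Cl2, 40 °C
Reagents that add atoms: none
Why: Olefin cross-metathesis of a terminal alkene with an enal partner is E-selective and is driven by loss of volatile propene.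

**Step 2**
Reactants: 3 tert-butyl [(E)-6-oxohex-4-en-1-yl]carbamate
Product: 4 tert-butyl (R)-2-(2-oxoethyl)pyrrolidine-1-carboxylate
Conditions: (S)-2-{bis[3,5-bis(trifluoromethyl)phenyl](trimethylsilyloxy)methyl}pyrrolidine (20 mol %), PhCO2H (20 mol %), CHCl3, −50 to −30 °C
Reagents that add atoms: none
Why: In this intramolecular aza-Michael addition under iminium catalysis, the silyloxydiarylmethyl group blocks one face of the E-iminium ion, so the carbamate N closes 5-exo-trig from the open face and sets the (R) centre, the first stereocentre, from an achiral substrate.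

**Step 3**
Reactants: 4 tert-butyl (R)-2-(2-oxoethyl)pyrrolidine-1-carboxylate
Product: 7 tert-butyl (R)-2-[(E)-3-nitroprop-2-en-1-yl]pyrrolidine-1-carboxylate, via nitro aldol 5 (not isolated), via nitro mesylate 6 (not isolated)
Conditions: MeNO2 (10 equiv), KOtBu (10 mol %), THF/t-BuOH, 0 °C; then MsCl, Et3N, CH2Cl2, −10 °C
Reagents that add atoms: nitromethane, C[N+](=O)[O-]
Why: A Henry reaction followed by E1cB loss of mesylate gives the conjugated E-nitroalkene, and the low temperature and short base contact avoid retro-aza-Michael erosion of the pyrrolidine centre.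

**Step 4**
Reactants: 7 tert-butyl (R)-2-[(E)-3-nitroprop-2-en-1-yl]pyrrolidine-1-carboxylate; 8 4-methylpent-1-en-3-one
Product: 10 tert-butyl (R)-2-{[(1R,6R)-2,2-dimethyl-6-nitro-3-oxocyclohexyl]methyl}pyrrolidine-1-carboxylate, via open-chain nitro enone 9 (not isolated)
Conditions: 8 (1.5 equiv, slow addition), 1-[(1R,2R)-2-aminocyclohexyl]-3-[3,5-bis(trifluoromethyl)phenyl]thiourea (20 mol %; the (1S,2S) antipode is used if the sense proves opposite), PhCO2H (20 mol %), BHT (trace), toluene, rt
Reagents that add atoms: none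
Why: Proposed new method: the primary amine condenses with the vinyl ketone to a cross-conjugated 2-aminodiene whose fully substituted enamine carbon adds to the thiourea-bound nitroalkene on the Si face of its β-carbon (catalyst control, the remote pyrrolidine centre is a spectator), forging the CMe2–CH bond and the (R) methine, after which the nitronate closes 6-endo-trig onto the vinyl iminium ion (9 in catalyst-bound form) and hydrolysis releases the ketone with the epimerisable nitro group equatorial; the closest known reaction types are the amine-catalysed formal Diels–Alder (double Michael) reaction of methyl enones with nitroalkenes and the primary-amine-thiourea addition of α,α-disubstituted aldehydes to nitroalkenes, neither shown for an α′,α′-dialkyl vinyl ketone that creates a quaternary carbon.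

**Step 5**
Reactants: 10 nitro ketone; 11 phenylhydrazine
Product: 13 tert-butyl (R)-2-{[(2R,3R)-1,1-dimethyl-3-nitro-2,3,4,9-tetrahydro-1H-carbazol-2-yl]methyl}pyrrolidine-1-carboxylate, via phenylhydrazone 12 (not isolated)
Conditions: PhNHNH2 (1.2 equiv), AcOH, 80 °C
Reagents that add atoms: none
Why: In this Fischer indole synthesis only the CH2 side of the ketone can form the ene-hydrazine because the other α-carbon is quaternary, so one regioisomer results, the C2 and pyrrolidine centres are untouched, and the nitro-bearing carbon is reset in step 6.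

**Step 6**
Reactants: 13 nitro tetrahydrocarbazole
Product: 14 tert-butyl (R)-2-{[(2R,3S)-3-(hydroxymethyl)-1,1-dimethyl-3-nitro-2,3,4,9-tetrahydro-1H-carbazol-2-yl]methyl}pyrrolidine-1-carboxylate
Conditions: 37% aq CH2O (5 equiv), Et3N (20 mol %), THF, rt
Reagents that add atoms: formaldehyde, C=O
Why: In this Henry reaction the planar nitronate takes up the small electrophile anti to the neighbouring C2 side chain, and because the addition is reversible it also equilibrates to the isomer with CH2OH equatorial and NO2 axial, which sets the quaternary centre with N trans to the C2–H.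

**Step 7**
Reactants: 14 nitro alcohol
Product: 15 tert-butyl (R)-2-{[(2R,3S)-3-amino-3-(hydroxymethyl)-1,1-dimethyl-2,3,4,9-tetrahydro-1H-carbazol-2-yl]methyl}pyrrolidine-1-carboxylate
Conditions: H2 (4 atm), neutral Raney Ni, MeOH, rt
Reagents that add atoms: none
Why: Catalytic hydrogenation of a β-nitro alcohol to the β-amino alcohol breaks no bond at the stereocentre, leaves the indole and Boc group intact, and the neutral medium suppresses retro-Henry cleavage.

**Step 8**
Reactants: 15 amino alcohol
Product: 18 tert-butyl (R)-2-{[(2R,3S,4aS)-3-(hydroxymethyl)-1,1-dimethyl-3,4a-(iminocarbonyloxy)-2,3,4,4a-tetrahydro-1H-carbazol-2-yl]methyl}pyrrolidine-1-carboxylate (NH on C3 and O on C4a), via caesium carbamate 16 (not isolated), via 4a-iodoindolenine 17 (not isolated)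
Conditions: CO2 (1 atm), Cs2CO3 (1.2 equiv), DMF, rt; then NIS (1.05 equiv), 0 °C
Reagents that add atoms: carbon dioxide, O=C=O
Why: Proposed new method: CO2/Cs2CO3 turn the hindered amine into its caesium carbamate, NIS iodinates the indole at C4a from the open face anti to the axial N and axial methyl, and the carbamate oxygen, held 1,3-diaxial to C4a, displaces iodide from the rear (6-exo-tet), so the tether fixes the new C–O centre as (S) and unveils the 3H-indole; the closest known reaction types are the amine/CO2/alkyl halide carbamate synthesis, the CO2-incorporating halocyclisation of unsaturated amines and the iodine-mediated intramolecular dearomative oxidative coupling of indoles with carbon nucleophiles, but a CO2-derived carbamate oxygen has not been used to capture indole C3.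

**Step 9**
Reactants: 18 bridged carbamate alcohol
Product: 19 tert-butyl (R)-2-{[(2R,3S,4aS)-3-formyl-1,1-dimethyl-3,4a-(iminocarbonyloxy)-2,3,4,4a-tetrahydro-1H-carbazol-2-yl]methyl}pyrrolidine-1-carboxylate
Conditions: Dess–Martin periodinane (1.3 equiv), CH2Cl2, rt
Reagents that add atoms: none
Why: Dess–Martin oxidation of the primary alcohol is neutral and spares the imine, carbamate and Boc group, and the aldehyde cannot epimerise because its α-carbon is quaternary.

**Step 10**
Reactants: 19 Boc amino aldehyde
Product: 21 penicimutamide B, via amino aldehyde 20 (not isolated)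
Conditions: TFA/CH2Cl2 (1:4), 0 °C to rt; then sat. aq NaHCO3
Reagents that add atoms: none
Why: Acidolysis of Boc frees the pyrrolidine N, which adds to the aldehyde across the two trans-diequatorial arms to give an all-chair trans-fused indolizidine, and the carbinolamine equilibrates through the iminium ion (no enamine is possible) to the axial OH stabilised by the anomeric nN→σ*C–O interaction, which is the (R) centre of the target.

**Compound list**
1 | tert-butyl pent-4-en-1-ylcarbamate | C=CCCCNC(=O)OC(C)(C)C | starting material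
2 | (E)-but-2-enal (crotonaldehyde) | C/C=C/C=O | starting material
3 | tert-butyl [(E)-6-oxohex-4-en-1-yl]carbamate | O=C/C=C/CCCNC(=O)OC(C)(C)C | intermediate
4 | tert-butyl (R)-2-(2-oxoethyl)pyrrolidine-1-carboxylate | O=CC[C@H]1CCCN1C(=O)OC(C)(C)C | intermediate
5 | tert-butyl (2R)-2-(2-hydroxy-3-nitropropyl)pyrrolidine-1-carboxylate (carbinol epimers) | [O-][N+](=O)CC(O)C[C@H]1CCCN1C(=O)OC(C)(C)C | intermediate
6 | methanesulfonate of 5 | [O-][N+](=O)CC(OS(C)(=O)=O)C[C@H]1CCCN1C(=O)OC(C)(C)C | intermediate
7 | tert-butyl (R)-2-[(E)-3-nitroprop-2-en-1-yl]pyrrolidine-1-carboxylate | [O-][N+](=O)/C=C/C[C@H]1CCCN1C(=O)OC(C)(C)C | intermediate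
8 | 4-methylpent-1-en-3-one (isopropyl vinyl ketone) | C=CC(=O)C(C)C | starting material
9 | tert-butyl (R)-2-[(2R)-3,3-dimethyl-2-(nitromethyl)-4-oxohex-5-en-1-yl]pyrrolidine-1-carboxylate | C=CC(=O)C(C)(C)[C@H](C[N+](=O)[O-])C[C@H]1CCCN1C(=O)OC(C)(C)C | intermediate
10 | tert-butyl (R)-2-{[(1R,6R)-2,2-dimethyl-6-nitro-3-oxocyclohexyl]methyl}pyrrolidine-1-carboxylate | CC1(C)C(=O)CC[C@@H]([N+](=O)[O-])[C@@H]1C[C@H]1CCCN1C(=O)OC(C)(C)C | intermediate
11 | phenylhydrazine | NNc1ccccc1 | starting material
12 | phenylhydrazone of 10 | CC1(C)C(=NNc2ccccc2)CC[C@@H]([N+](=O)[O-])[C@@H]1C[C@H]1CCCN1C(=O)OC(C)(C)C | intermediate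
13 | tert-butyl (R)-2-{[(2R,3R)-1,1-dimethyl-3-nitro-2,3,4,9-tetrahydro-1H-carbazol-2-yl]methyl}pyrrolidine-1-carboxylate | CC1(C)c2[nH]c3ccccc3c2C[C@@H]([N+](=O)[O-])[C@@H]1C[C@H]1CCCN1C(=O)OC(C)(C)C | intermediate
14 | (2R,3S)-3-hydroxymethyl-3-nitro analogue of 13 (CH2OH trans to the C2 side chain) | CC1(C)c2[nH]c3ccccc3c2C[C@](CO)([N+](=O)[O-])[C@@H]1C[C@H]1CCCN1C(=O)OC(C)(C)C | intermediate
15 | (2R,3S)-3-amino-3-hydroxymethyl analogue of 13 | CC1(C)c2[nH]c3ccccc3c2C[C@](CO)(N)[C@@H]1C[C@H]1CCCN1C(=O)OC(C)(C)C | intermediate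
16 | caesium N-carboxylate (carbamate salt) of 15 | CC1(C)c2[nH]c3ccccc3c2C[C@](CO)(NC(=O)[O-])[C@@H]1C[C@H]1CCCN1C(=O)OC(C)(C)C.[Cs+] | intermediate
17 | (4aR)-4a-iodo-4aH-carbazole (3-iodoindolenine) form of 16, I anti to the carbamate | CC1(C)C2=Nc3ccccc3[C@]2(I)C[C@](CO)(NC(=O)[O-])[C@@H]1C[C@H]1CCCN1C(=O)OC(C)(C)C.[Cs+] | intermediate
18 | (2R,3S,4aS) bridged cyclic carbamate (C3–NH–CO–O–C4a), 3H-indole, 3-CH2OH, N-Boc-(R)-pyrrolidin-2-ylmethyl at C2 | CC1(C)C2=Nc3ccccc3[C@@]23C[C@](CO)(NC(=O)O3)[C@@H]1C[C@H]1CCCN1C(=O)OC(C)(C)C | intermediate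
19 | 3-formyl analogue of 18 | CC1(C)C2=Nc3ccccc3[C@@]23C[C@](C=O)(NC(=O)O3)[C@@H]1C[C@H]1CCCN1C(=O)OC(C)(C)C | intermediate
20 | N-deprotected amino aldehyde from 19 | CC1(C)C2=Nc3ccccc3[C@@]23C[C@](C=O)(NC(=O)O3)[C@@H]1C[C@H]1CCCN1 | intermediate
21 | penicimutamide B | CC1(C)C2=Nc3ccccc3[C@@]23C[C@]2(NC(=O)O3)[C@@H]1C[C@H]1CCCN1[C@@H]2O | target

**Total step count:** 10. **Longest linear sequence:** 10 (fully linear from 1).

**Three steps most likely to fail**

Step 4 (new reaction). The hindered isopropyl side may not form the enamine. The catalyst may be lost by aza-Michael addition to 8. Product 10 may add to excess 8. The fallback sets out from 7 and returns at 10. Isobutyraldehyde is added to 7 with the same primary-amine thiourea, which is the established conjugate addition of α,α-disubstituted aldehydes to nitroalkenes, to give the γ-nitro aldehyde F1. Excess vinylmagnesium bromide at −78 °C gives the allylic alcohol F2; its first equivalent masks the nitro group as the nitronate. Dess–Martin oxidation delivers enone 9, now isolated, and catalytic DBU closes it by intramolecular nitro-Michael addition to 10.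

Step 8 (new reaction). The hindered carbamate may lose CO2. The 4a-iodoindolenine may eliminate or rearrange faster than it is captured. The fallback sets out from 15 and returns at 18. TBSCl/imidazole gives the silyl ether F3, and phenyl chloroformate/pyridine gives the phenyl carbamate F4. mCPBA at −20 °C, steered by hydrogen bonding to the axial carbamate N–H, oxidises the indole to the syn 4a-hydroxyindolenine F5. DBU induces attack of the tertiary alkoxide on the phenyl carbamate to give the silylated bridged carbamate F6. TBAF then frees 18.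

Step 5. The neopentyl ketone forms its hydrazone slowly, and hot AcOH may cleave Boc. The fallback sets out from 10 and returns at 13. Ketone 10 is heated with 2-iodoaniline, Pd(OAc)2 and DABCO in DMF at 105 °C. Condensation gives the N-(2-iodophenyl) enamine F7, which closes by intramolecular Heck reaction to 13 without any acid.

**Further compounds**
F1 | step 4 | tert-butyl (R)-2-[(2R)-3,3-dimethyl-2-(nitromethyl)-4-oxobutyl]pyrrolidine-1-carboxylate | O=CC(C)(C)[C@H](C[N+](=O)[O-])C[C@H]1CCCN1C(=O)OC(C)(C)C
F2 | step 4 | tert-butyl (R)-2-[(2R)-4-hydroxy-3,3-dimethyl-2-(nitromethyl)hex-5-en-1-yl]pyrrolidine-1-carboxylate (carbinol epimers) | C=CC(O)C(C)(C)[C@H](C[N+](=O)[O-])C[C@H]1CCCN1C(=O)OC(C)(C)C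
F3 | step 8 | O-TBS ether of 15 | CC1(C)c2[nH]c3ccccc3c2C[C@](CO[Si](C)(C)C(C)(C)C)(N)[C@@H]1C[C@H]1CCCN1C(=O)OC(C)(C)C
F4 | step 8 | N-phenoxycarbonyl derivative of F3 | CC1(C)c2[nH]c3ccccc3c2C[C@](CO[Si](C)(C)C(C)(C)C)(NC(=O)Oc2ccccc2)[C@@H]1C[C@H]1CCCN1C(=O)OC(C)(C)C
F5 | step 8 | (4aS)-4a-hydroxy-4aH-carbazole (3-hydroxyindolenine) from F4, OH syn to the carbamate | CC1(C)C2=Nc3ccccc3[C@@]2(O)C[C@](CO[Si](C)(C)C(C)(C)C)(NC(=O)Oc2ccccc2)[C@@H]1C[C@H]1CCCN1C(=O)OC(C)(C)C
F6 | step 8 | O-TBS ether of 18 | CC1(C)C2=Nc3ccccc3[C@@]23C[C@](CO[Si](C)(C)C(C)(C)C)(NC(=O)O3)[C@@H]1C[C@H]1CCCN1C(=O)OC(C)(C)C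
F7 | step 5 | N-(2-iodophenyl) enamine of 10 | CC1(C)C(Nc2ccccc2I)=CC[C@@H]([N+](=O)[O-])[C@@H]1C[C@H]1CCCN1C(=O)OC(C)(C)C
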